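**Retrosynthetic overview**
1. Target 20 is a depside. The aryl ester C(=O)–O bond between ring A acid 17 and ring B phenol 12 is cut, and the ring B carboxyl is carried as its benzyl ester, the only protecting group.
2. The route rests on ring B (C1' carboxyl, C2' OMe, C4' acylated O, C6' propyl), whose two meta oxygens must differ. C1', C2', C3', C6' map onto C5, C4, C3, C6 of 2-pyrone 5, and C4'/C5' come from ketene bis(silyl) acetal 8.
3. A (4+2) addition across pyrone C3/C6, then loss of CO2 and Me3SiOH, gives the arene with C2'-OMe and a free C4'-OH from the outset.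
4. Pyrone 5 comes from ethyl 3-oxohexanoate (transesterification, malonyl dichloride annulation, O-methylation), 8 from trimethylsilyl acetate, and acid 17 from olivetol (methylation, Vilsmeier formylation, Pinnick oxidation).
5. Ring order: pyrone ring, then ring B (the only carbocycle made; ring A is bought), then ester coupling and hydrogenolysis.

Key step: step 5

Remark: the target has no stereocentre; ring B atoms carry primes (C1' bears the carboxyl), and the bridged adduct 9 forms as a racemate whose two stereocentres disappear on aromatization.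

**Route**

Step 1
Reactants: 1 ethyl 3-oxohexanoate
Product: 2 benzyl 3-oxohexanoate
Conditions: BnOH (1.1 equiv), DMAP (cat.), toluene, reflux, EtOH distilled off
Reagents that add atoms: benzyl alcohol, OCc1ccccc1
Why: Transesterification of a beta-keto ester, which exchanges its alkoxy group readily (through the acylketene or DMAP catalysis) and is driven by removal of ethanol.

Step 2
Reactants: 2 benzyl 3-oxohexanoate; 3 malonyl dichloride
Product: 4 benzyl 4-hydroxy-2-oxo-6-propyl-2H-pyran-5-carboxylate
Conditions: 3 (1.1 equiv), CH2Cl2, rt then 40 °C, N2 sweep to remove HCl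
Reagents that add atoms: none
Why: Double acylation of the enolized beta-keto ester by malonyl dichloride (C-acylation at the alpha carbon and O-acylation of the ketone enol) is the known annulation to 5-alkoxycarbonyl-4-hydroxy-6-alkyl-2-pyrones.

Step 3
Reactants: 4 benzyl 4-hydroxy-2-oxo-6-propyl-2H-pyran-5-carboxylate
Product: 5 benzyl 4-methoxy-2-oxo-6-propyl-2H-pyran-5-carboxylate
Conditions: Me2SO4, K2CO3, acetone, reflux
Reagents that add atoms: dimethyl sulfate, COS(=O)(=O)OC
Why: O-alkylation of the acidic vinylogous acid of a 4-hydroxy-2-pyrone with dimethyl sulfate and carbonate should favour the 4-methoxy-2-pyrone over the 2-methoxy-4-pyrone and leaves the benzyl ester untouched.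

Step 4
Reactants: 6 trimethylsilyl acetate
Product: 8 1,1-bis(trimethylsilyloxy)ethene, via lithium enolate 7 (not isolated)
Conditions: LiN(iPr)2 (LDA), THF, −78 °C; then Me3SiCl, −78 °C → rt; distillation under reduced pressure
Reagents that add atoms: chlorotrimethylsilane, C[Si](C)(C)Cl
Why: Kinetic enolization of the silyl ester and O-silylation of the enolate is the standard preparation of ketene bis(trimethylsilyl) acetals.

Step 5
Reactants: 5 benzyl 4-methoxy-2-oxo-6-propyl-2H-pyran-5-carboxylate; 8 1,1-bis(trimethylsilyloxy)ethene
Product: 12 benzyl 4-hydroxy-2-methoxy-6-propylbenzoate, via bridged lactone adduct 9 (not isolated), via bis(silyloxy)cyclohexadiene 10 (not isolated), via aryl trimethylsilyl ether 11 (not isolated)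
Conditions: 8 (4 equiv), toluene, 140 °C, sealed tube; then 1 M HCl, THF, rt
Reagents that add atoms: none
Why: The CH2 terminus of electron-rich 8 adds to pyrone C6 (beta to the C5 benzyl ester and attached to the ring oxygen) and the resulting bis(silyloxy)carbenium carbon is captured by C3 of the dienolate, so that the C5'–C6' and C3'–C4' bonds form in an inverse-electron-demand Diels–Alder sense (asynchronous or stepwise) to give bridged lactone 9. Retro-(4+2) extrusion of CO2 from 9 gives diene 10, elimination of Me3SiOH across C4'/C5' aromatizes it to silyl ether 11, and the acidic work-up frees phenol 12. The closest known reaction type is the cycloaddition of alkyl coumalates (5-alkoxycarbonyl-2-pyrones) with ketene acetals to give 4-alkoxybenzoates with loss of CO2 and alcohol; here both acetal groups are silyl so the para oxygen emerges free, and because the 4-methoxy and 6-propyl groups make 5 a slower diene than the parent coumalates, an excess of 8 and sealed-vessel heating are used. Ring B is closed as a six-membered carbocycle by (4+2) annulation across pyrone C3 and C6, with pyrone C2 and O1 leaving as CO2. The two bridgehead stereocentres of 9 form as a racemate and vanish on aromatization, so no stereocontrol is required. The step needs regiocontrol only: the C5 ester makes C6 the electrophilic end of the diene, which places the oxygen-bearing carbon of 8 at C4' para to the carboxyl and leaves the pyrone-derived methoxy at C2'.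

Step 6
Reactants: 13 olivetol (5-pentylbenzene-1,3-diol)
Product: 14 1,3-dimethoxy-5-pentylbenzene
Conditions: Me2SO4 (2.5 equiv), K2CO3, acetone, reflux
Reagents that add atoms: dimethyl sulfate, COS(=O)(=O)OC
Why: Williamson-type O-methylation of both phenols of a resorcinol with dimethyl sulfate and carbonate is routine.

Step 7
Reactants: 14 1,3-dimethoxy-5-pentylbenzene
Product: 16 2,4-dimethoxy-6-pentylbenzaldehyde, via aryl iminium chloride 15 (not isolated)
Conditions: POCl3, DMF, 0 °C → 70 °C; then ice/H2O
Reagents that add atoms: N,N-dimethylformamide, CN(C)C=O; water, O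
Why: Vilsmeier–Haack formylation of a 5-alkylresorcinol dimethyl ether should occur at the position para to one methoxy and ortho to the other and to the alkyl chain, not at the more crowded carbon between the two methoxy groups, and the two such positions are equivalent by symmetry.

Step 8
Reactants: 16 2,4-dimethoxy-6-pentylbenzaldehyde
Product: 17 2,4-dimethoxy-6-pentylbenzoic acid
Conditions: NaClO2, NaH2PO4, 2-methyl-2-butene, t-BuOH/H2O, rt
Reagents that add atoms: sodium chlorite, [Na+].[O-]Cl=O
Why: Pinnick oxidation converts the hindered aryl aldehyde to the acid, and the alkene scavenger traps hypochlorous acid before it can chlorinate the electron-rich ring.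

Step 9
Reactants: 17 2,4-dimethoxy-6-pentylbenzoic acid; 12 benzyl 4-hydroxy-2-methoxy-6-propylbenzoate
Product: 19 benzyl 4-[(2,4-dimethoxy-6-pentylbenzoyl)oxy]-2-methoxy-6-propylbenzoate, via mixed trifluoroacetic anhydride 18 (not isolated)
Conditions: (CF3CO)2O (2 equiv), toluene, 0 °C → rt, 17 activated first, then 12 added
Reagents that add atoms: none
Why: Depside esterification through the mixed trifluoroacetic anhydride, whose di-ortho-substituted electron-rich aroyl group ionizes to a stabilized acylium and acylates the C4' phenol, while the benzyl ester tolerates the trifluoroacetic acid formed.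

Step 10
Reactants: 19 benzyl 4-[(2,4-dimethoxy-6-pentylbenzoyl)oxy]-2-methoxy-6-propylbenzoate
Product: 20 4-[(2,4-dimethoxy-6-pentylbenzoyl)oxy]-2-methoxy-6-propylbenzoic acid (target)
Conditions: H2 (1 atm), Pd on carbon (Pd/C, 10%), EtOAc, rt
Reagents that add atoms: none
Why: Catalytic hydrogenolysis cleaves the benzylic C–O bond of the benzyl ester under neutral conditions that leave the aryl ester link, the methyl ethers and both arenes intact.

**Compound list**
1 | ethyl 3-oxohexanoate | CCCC(=O)CC(=O)OCC | starting material
2 | benzyl 3-oxohexanoate | CCCC(=O)CC(=O)OCc1ccccc1 | intermediate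
3 | malonyl dichloride | O=C(Cl)CC(=O)Cl | starting material
4 | benzyl 4-hydroxy-2-oxo-6-propyl-2H-pyran-5-carboxylate | CCCC1=C(C(=O)OCc2ccccc2)C(O)=CC(=O)O1 | intermediate
5 | benzyl 4-methoxy-2-oxo-6-propyl-2H-pyran-5-carboxylate | CCCC1=C(C(=O)OCc2ccccc2)C(OC)=CC(=O)O1 | intermediate
6 | trimethylsilyl acetate | CC(=O)O[Si](C)(C)C | starting material
7 | lithium 1-(trimethylsilyloxy)ethenolate (not isolated) | C=C([O-])O[Si](C)(C)C.[Li+] | intermediate
8 | 1,1-bis(trimethylsilyloxy)ethene | C=C(O[Si](C)(C)C)O[Si](C)(C)C | intermediate
9 | benzyl 5-methoxy-3-oxo-1-propyl-8,8-bis(trimethylsilyloxy)-2-oxabicyclo[2.2.2]oct-5-ene-6-carboxylate (racemic, not isolated) | CCCC12CC(O[Si](C)(C)C)(O[Si](C)(C)C)C(C(=O)O1)C(OC)=C2C(=O)OCc1ccccc1 | intermediate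
10 | benzyl 2-methoxy-6-propyl-4,4-bis(trimethylsilyloxy)cyclohexa-1(6),2-diene-1-carboxylate (not isolated) | CCCC1=C(C(=O)OCc2ccccc2)C(OC)=CC(O[Si](C)(C)C)(O[Si](C)(C)C)C1 | intermediate
11 | benzyl 2-methoxy-6-propyl-4-(trimethylsilyloxy)benzoate (not isolated) | CCCc1cc(O[Si](C)(C)C)cc(OC)c1C(=O)OCc1ccccc1 | intermediate
12 | benzyl 4-hydroxy-2-methoxy-6-propylbenzoate | CCCc1cc(O)cc(OC)c1C(=O)OCc1ccccc1 | intermediate
13 | olivetol (5-pentylbenzene-1,3-diol) | CCCCCc1cc(O)cc(O)c1 | starting material
14 | 1,3-dimethoxy-5-pentylbenzene | CCCCCc1cc(OC)cc(OC)c1 | intermediate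
15 | N-[(2,4-dimethoxy-6-pentylphenyl)methylidene]-N-methylmethanaminium chloride (not isolated) | CCCCCc1cc(OC)cc(OC)c1C=[N+](C)C.[Cl-] | intermediate
16 | 2,4-dimethoxy-6-pentylbenzaldehyde | CCCCCc1cc(OC)cc(OC)c1C=O | intermediate
17 | 2,4-dimethoxy-6-pentylbenzoic acid | CCCCCc1cc(OC)cc(OC)c1C(=O)O | intermediate
18 | 2,4-dimethoxy-6-pentylbenzoic trifluoroacetic anhydride (not isolated) | CCCCCc1cc(OC)cc(OC)c1C(=O)OC(=O)C(F)(F)F | intermediate
19 | benzyl 4-[(2,4-dimethoxy-6-pentylbenzoyl)oxy]-2-methoxy-6-propylbenzoate | CCCCCc1cc(OC)cc(OC)c1C(=O)Oc1cc(CCC)c(C(=O)OCc2ccccc2)c(OC)c1 | intermediate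
20 | 4-[(2,4-dimethoxy-6-pentylbenzoyl)oxy]-2-methoxy-6-propylbenzoic acid | CCCCCc1cc(OC)cc(OC)c1C(=O)Oc1cc(CCC)c(C(=O)O)c(OC)c1 | target

**Step count**
Total: 10 steps. Longest linear sequence: 6 steps (steps 1, 2, 3, 5, 9, 10, from ethyl 3-oxohexanoate).

**Steps most likely to fail**

Step 5. The pyrone, made less electrophilic by its 4-methoxy group and crowded at C6 by the propyl chain, may react too slowly, so that the ketene acetal is consumed by protodesilylation or silyl migration first. Alternatively, conjugate addition at C6 may end in silyl transfer without ring closure. The fallback builds ring B by a normal-demand Diels–Alder reaction of an oxygenated diene with an ynoate. It sets out from 2, which is treated with LiN(SiMe3)2 and (CF3SO2)2O in THF at −78 °C to give benzyl (Z)-3-(trifluoromethylsulfonyloxy)hex-2-enoate F1. A second equivalent of LiN(SiMe3)2 eliminates triflate anti to the C2 hydrogen to give benzyl hex-2-ynoate F2. Silylation of 4,4-dimethoxybut-3-en-2-one (Me3SiCl, Et3N, ZnCl2) gives 1,1-dimethoxy-3-(trimethylsilyloxy)buta-1,3-diene F3. Heating F2 with F3 in toluene should join the nucleophilic CH2 terminus of the diene to the propyl-bearing alkyne carbon and give benzyl 6,6-dimethoxy-2-propyl-4-(trimethylsilyloxy)cyclohexa-1,4-diene-1-carboxylate F4. Loss of methanol aromatizes F4 to silyl ether 11, where the fallback rejoins the route, and the acidic work-up of step 5 gives 12.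

Step 2. Self-condensation of malonyl dichloride and acid-promoted degradation of the benzyl ester may outrun the double acylation, and the two acylations may not both take place on the same keto ester. The fallback separates the two bond formations. It sets out from 2, which is C-acylated under soft enolization (MgCl2, pyridine, CH2Cl2) with methyl 3-chloro-3-oxopropanoate to give 1-benzyl 5-methyl 2-butanoyl-3-oxopentanedioate F5. Heating F5 with DBU in toluene closes the enol of the butanoyl ketone onto the methyl ester with loss of methanol and returns to the route at 4.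

Step 9. Acyl transfer from the di-ortho-substituted aroyl donor may be slow, so that trifluoroacetylation of the phenol or cleavage of the benzyl ester by the acid formed competes. The fallback replaces the acidic mixed-anhydride coupling with acylation of a preformed phenoxide. It sets out from 17, which is converted with oxalyl chloride and catalytic DMF in CH2Cl2 into 2,4-dimethoxy-6-pentylbenzoyl chloride F6. Phenol 12 is deprotonated with NaH in THF to sodium 4-(benzyloxycarbonyl)-3-methoxy-5-propylphenolate F7. F6 and F7 combine at 0 °C to rt and return to the route at 19.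

**Further compounds**
F1 | step 5 | benzyl (Z)-3-(trifluoromethylsulfonyloxy)hex-2-enoate | CCC/C(OS(=O)(=O)C(F)(F)F)=C/C(=O)OCc1ccccc1
F2 | step 5 | benzyl hex-2-ynoate | CCCC#CC(=O)OCc1ccccc1
F3 | step 5 | 1,1-dimethoxy-3-(trimethylsilyloxy)buta-1,3-diene | C=C(O[Si](C)(C)C)C=C(OC)OC
F4 | step 5 | benzyl 6,6-dimethoxy-2-propyl-4-(trimethylsilyloxy)cyclohexa-1,4-diene-1-carboxylate | CCCC1=C(C(=O)OCc2ccccc2)C(OC)(OC)C=C(O[Si](C)(C)C)C1
F5 | step 2 | 1-benzyl 5-methyl 2-butanoyl-3-oxopentanedioate | CCCC(=O)C(C(=O)OCc1ccccc1)C(=O)CC(=O)OC
F6 | step 9 | 2,4-dimethoxy-6-pentylbenzoyl chloride | CCCCCc1cc(OC)cc(OC)c1C(=O)Cl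
F7 | step 9 | sodium 4-(benzyloxycarbonyl)-3-methoxy-5-propylphenolate | CCCc1cc([O-])cc(OC)c1C(=O)OCc1ccccc1.[Na+]
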